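All runs are simulated from invented constants, noise included.

in all of them: substrate 0.25 M

|  | coupling partner | remark | time |
|---|---|---|---|
| midnight | 0.13 M | run made earlier |  |
| dawn | 0.90 M | run made earlier |  |
| oak | 0.250 M |  | 2.0 h |
| larch | 1.00 M |  | 2.0 h |

| run | time / min | single product / % | substrate / % |
|---|---|---|---|
| midnight | 10.0 | 37.6 | 54.0 |
| midnight | 20.0 | 38.5 | 54.6 |
| midnight | 30.0 | 38.4 | 55.1 |
| midnight | 40.0 | 37.7 | 54.2 |
| midnight | 50.0 | 38.0 | 53.4 |
| midnight | 60.0 | 38.4 | 53.5 |
| dawn | 5.00 | 19.2 | 0.2 |
| dawn | 8.00 | 13.4 | 0.1 |
| dawn | 12.0 | 9.5 | 0.1 |
| dawn | 20.0 | 8.2 | 0.2 |
| dawn | 40.0 | 6.9 | 0 |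
| dawn | 60.0 | 6.9 | 0.4 |

(each reading ± 0.5 percentage points)

- the analysis behind the earlier runs scatters by 0.5 percentage points, standard deviation
- what may be going on: substrate + coupling partner -> single product; substrate + coupling partner -> other mono adduct; coupling partner + single product -> bis adduct; coupling partner + other mono adduct -> bis adduct; coupling partner -> decomposed reagent; 2 coupling partner -> self-condensation product

* which of these holds the largest part of the substrate at the end of oak (bis adduct / single product / substrate / other mono adduct)
* which of these holds the largest part of the substrate at the end of larch (bis adduct / single product / substrate / other mono adduct)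
* amount of single product at the end of larch, in percent of the substrate charged

1. The time of reading, 2.0 h, is a poor clock for these flasks. Midnight reads 37.6% of single product after 10.0 min and 38.4% after 60.0 min, against a scatter of 0.5 percentage points, with 53.5% of substrate still present. Dawn reads 6.9% after 40.0 min and 6.9% after 60.0 min. Midnight's stop is therefore read as the loss of coupling partner, the limiting reagent there, and the useful clock is equivalents of partner per substrate.

2. A mono adduct holds one partner per substrate and the bis adduct holds two, so full conversion to bis adduct demands 2 equivalents.

3. Midnight charges 0.520 equivalents and removes enough substrate to give 0.894 per equivalent. This is a lower figure, since its bis adduct is unread.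

4. Dawn charges 3.60 equivalents, and its substrate reads 0.4%. Taking single product as the one unfinished adduct gives 0.536. This is the capture share: equivalents that reached substrate or its adducts, per equivalent charged. It is an upper figure, since other mono adduct is unread. Dawn's share stands lower than midnight's figure, so at dawn's higher charge more of each equivalent went elsewhere.

5. My reckoning: larch charges 4.00 equivalents, and at dawn's share that delivers 2.14, just above the demand, so bis adduct leads. Oak charges 1.00 equivalent, half of the demand, and that count by itself does not say which species leads. Midnight, with about half of oak's charge, reads single product as 82.6% of the substrate consumed, so my reckoning names single product for oak as a judgement from that reading. The share gives no figure for single product.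

6. The forecast names single product for oak and bis adduct for larch, with 3.5% of single product in larch, because “the rest pushes the remaining mono adduct on to bis”.

    substrate + coupling partner → single product (k = 6.90 M⁻¹ min⁻¹)
    substrate + coupling partner → other mono adduct (k = 1.00 M⁻¹ min⁻¹)
    coupling partner + single product → bis adduct (k = 0.990 M⁻¹ min⁻¹)
    coupling partner + other mono adduct → bis adduct (k = 1.30 M⁻¹ min⁻¹)
    coupling partner → decomposed reagent (k = 0.130 min⁻¹)
    2 coupling partner → self-condensation product (k = 0.0480 M⁻¹ min⁻¹)

Oak's largest holder is single product, at 61.3%. Larch's largest holder is bis adduct, at 95.5%. Larch's amount asked for is 4.26%, so the forecast stands. Below larch's charge, 0.849 M of partner is the nearest amount at which that figure has moved by 5 points. Larch's capture share, counting both mono adducts, is 0.489, below dawn's 0.536. The neighbour flask with 2.5 M of partner, 10.0 equiv, ends at 0.00956% of single product and a capture share of 0.200.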